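## Structural features

The target is a spirolactone of the 6,7-seco-ent-kaurane type. Ring A is a 4,4-dimethylcyclohex-2-en-1-one (C1 ketone, C2=C3, gem-dimethyl C4, C5 bearing C6H2OH) whose C10 is the spiro atom of a δ-lactone C10–C20H2–O–C7(=O)–C8–C9. The lactone is cis-fused through C8–C9 to ring C (C8, C9, C11–C14), and C8 and C13 are bridged by C15(=O)–C16(CH3)(OH), so that rings C and D form a bicyclo[3.2.1]octane. Four stereocentres are contiguous (C5, C10, C9, C8), with C9 wedged between the quaternary carbons C10 and C8, and two more (C13, C16) sit on the bicycle. The configuration read from the structure is 5R,8S,9S,10S,13R,16S, with C6 and C20 cis on ring A and the C16 hydroxyl on the exo face (the side of the C14 bridge). Fragile groups are the non-enolisable β-keto lactone C7/C8/C15 (retro-Claisen cleavage by nucleophiles), the tertiary α-ketol C15/C16 (ketol shift in base or acid), the enone (conjugate addition) and the free primary C6 hydroxyl. The real difficulty is the quaternary C8, bonded to two carbonyl carbons next to the congested C9, together with the C9/C10 relationship across a bond that is acyclic until the lactone exists. The key step uses the fact that C8 is bonded to both C7 and C15: this 1,3-dicarbonyl array lets the C7–C8 bond come from the C15 enolate and an activated carbonate on the C20 oxygen through a six-membered ring, which closes the lactone and fixes C8 relative to C9.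

## Logic of the disconnections

21 ⇒ 20. The O–Si bond at C6 is cut. The primary hydroxyl has to be masked through base, Lewis acid and oxidant; a tert-butyldiphenylsilyl ether is chosen because it survives aqueous acid (step 8) and hot acetic acid (step 11). The forward step needs a fluoride source acidic enough to spare the β-keto lactone and the α-ketol.

20 ⇒ 19. The C16–O bond is cut. C16 is the only enolisable carbon of 19 (C8 is quaternary, the ring A ketone has no α-hydrogen), so the oxygen can come last and the α-ketol is absent from all earlier steps. The forward step must deliver oxygen to the exo face of the bicyclic enolate.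

19 ⇒ 18. The C13–C16 bond (ring D) is cut. This turns the bicyclo[3.2.1]octane into a cyclohexene with a propanoyl group on C8. The forward radical closure needs that group axial and cis to C9–H and a ketone that enolises in one direction only; the quaternary C8 of 18 provides both.

18 ⇒ 17 (key step). The C7–C8 bond is cut. This removes the lactone ring and the quaternary stereocentre at once and leaves a ketone and a carbonate derivative joined through C9–C10–C20–O. The forward step needs an acyl donor on O20 that loses a weakly basic leaving group, and a C8 that can be enolised. The spatial arrangements of 17 and 18 match those of 21 atom by atom at C5, C9 and C10, so the structures needed no correction. Two spectator features of the precursor are changed: the C6 silyl ether is tert-butyldiphenylsilyl and not tert-butyldimethylsilyl (see above), and the C8 configuration of 17 is left uncontrolled on purpose because it is erased on enolisation.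

17 ⇒ 15 + 16. The O20–C7 bond is cut. The neopentyl primary alcohol of 15 is the only hydroxyl present, so acylation by 16 needs no selectivity.

15 ⇒ 12 + 13 (through 14). The C9–C11 and C8–C14 bonds are cut. A cyclohexene with a C12=C13 double bond and vicinal acyl and alkyl groups is the adduct of 13 with an E-enone. One cycloaddition replaces conjugate allylation, enolate allylation and metathesis. An allyl nucleophile would have to choose between two β-neopentyl enones, and an allyl halide between two α-positions; the cycloaddition avoids both choices. The forward step demands that the s-cis side-chain enone reacts faster than the s-trans-locked ring A enone and that the diene adds to the C9 face turned toward C1. The C20 hydroxyl is masked (12 ⇐ 11) so that no aluminium alkoxide can chelate and activate the ring A ketone.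

11 ⇒ 10 ⇒ 8 + 9. First the C20–H bond is cut (redox), then the C10–C9 bond. With C20 at the aldehyde level, C10 is the carbon of a 1,3-dicarbonyl and adds to the ynone 9 under amine catalysis; this installs the complete side-chain enone in one step, with no aldehyde/olefination sequence and no protecting group on O20. Demands: 9 must enter trans to C6 (so that C20 ends up cis to C6), and the hindered aldehyde must then be reduced in the presence of two enones.

8 ⇒ 6 + 7. The C10–C20 bond is cut. In the enone 6 the position C10 is the only acidic one (C2 is vinylic, C4 quaternary), so formylation needs no regiocontrol.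

6 ⇒ 5 ⇒ 2 + 3 (through 4). The O–Si bond and then the C5–C6 bond are cut. A hydroxymethyl anion equivalent from 3 adds to one of the two homotopic enone units of 2; this single catalytic step sets C5 and with it the absolute configuration, and the second enone unit survives as the ring A enone. The forward step demands enantioface control with a bulky silylmethyl nucleophile.

2 ⇒ 1. The second ring double bond is removed. Dehydrogenation of 1 can go in one direction only, because C4 is quaternary.

## Other disconnections considered

Alternative 1: The cut is C13–C16. In the forward sense Mn(OAc)3 oxidises the enol of the C8 propanoyl group of the spiro lactone A1 to the C16 radical, which adds 5-exo to C13 of the C12=C13 alkene and closes ring D to give the 16-deoxy ketone A2. In its favour: one step builds a ring, a C–C bond and the C13 stereocentre; the conditions are oxidative and weakly acidic, so the β-keto lactone and the enone are not at risk; the quaternary C8 leaves a single enolisation direction. Against it as the leading disconnection: it presupposes exactly what is hard, namely the quaternary C8, the cis-fused lactone and the axial propanoyl group, and leaves C16 oxygenation open; closure at C12 (6-exo, bicyclo[2.2.2]octane) is a conceivable competitor. Comparison: on structure the two steps are equal (one ring, one bond, one stereocentre each). On mechanism the radical closure is the better of the two in tolerance, since it involves no free enolate next to a congested 1,5-dicarbonyl array. On step economy there is no difference, because the closure is not a rival but the step that follows the chosen one (step 11 below uses it on 18).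

Alternative 2: The cut is C5–C10. In the forward sense a Lewis acid opens the C10–C20 epoxide of the epoxy cyclopentanol A3 at C10 while C5 migrates from the carbinol carbon C1 to C10; the cyclopentanol expands to ring A and the C1 ketone and C20 hydroxyl appear in the ring A block A4. In its favour: the 1,2-shift is stereospecific (inversion at C10, retention at C5), so the configuration of the quaternary C10 follows from the epoxide and not from the facial bias of an enolate. On this point it is the better of the two plans (compare step 5 below). It also delivers the two one-carbon arms on C10 already differentiated. Against it: A3 needs three defined stereocentres, including a diastereoselective epoxidation; migration of C2 can compete with migration of C5; A4 has a saturated ring A and C9 at the alcohol level, so debenzylation, oxidation, olefination, protection of O20 and introduction of the C2=C3 double bond must follow. Comparison: the step solves an early problem (C10) and says nothing about C8 or the lactone, so on structure it complements the chosen key step and does not replace it. On mechanism it is the more predictable of the two. On step economy it is worse, since the chosen route reaches the corresponding stage (11) in six steps from 1 without any of these adjustments.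

Alternative 3: The cuts are C8–C9 and C8–C14. In the forward sense the C8 methylene of the 3-oxopentanoate ester on O20 of the dienone A5 adds to C9 (6-exo, closing the lactone) and then to C14 (6-endo, closing ring C) of the C9=C11–C12(=O)–C13=C14 unit, giving the spiro lactone A6 with a C12 ketone. In its favour: two bonds, two rings and two stereocentres (C8, C9) arise in one operation, which is more than the chosen step builds and is the better on that count. C9 is set inside a six-membered transition state tied to C10, which may control the C9/C10 relationship better than the intermolecular cycloaddition of step 8; this is a real point for the alternative. The nucleophile is a soft β-keto ester anion under mild base. Against it: A6 carries a C12 ketone that has to become the C12=C13 alkene regioselectively in the presence of the C1 and C15 ketones, which costs at least two further steps and a chemoselectivity problem. The divinyl ketone of A5 is prone to polymerisation and offers two acceptor termini to the first addition. Comparison: on structure the alternative is richer per step. On mechanism it is reversible and so thermodynamically steerable, whereas the chosen acylation is kinetically funnelled and irreversible. On step economy the gain is used up by the removal of the C12 oxygen, so the overall count should be no better.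

Key step: step 10

Assumption: pent-1-yn-3-one (9) and (chloromethyl)dimethyl(propan-2-yloxy)silane (3) are taken as catalogue compounds, and the antipode of the ferrocenyl diphosphine that leads to the 5S series in step 2 is to be fixed by a preliminary run, since the sense of induction is not predicted here.

## Route

Step 1
Reactants: 1 4,4-dimethylcyclohex-2-en-1-one
Product: 2 4,4-dimethylcyclohexa-2,5-dien-1-one
Conditions: DDQ (1.5 equiv), 1,4-dioxane, reflux
Reagents that add atoms: none
Why: Quinone dehydrogenation of a cyclohexenone; hydride abstraction from the dienol can occur only at C5/C6 because C4 is quaternary. The symmetric dienone brings the ring A enone in from the start and later makes C10 the only acidic position of ring A.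

Step 2
Reactants: 2 4,4-dimethylcyclohexa-2,5-dien-1-one; 3 (chloromethyl)dimethyl(propan-2-yloxy)silane (used as its Grignard reagent)
Product: 5 (5S)-5-(hydroxymethyl)-4,4-dimethylcyclohex-2-en-1-one, via silane 4 (not isolated)
Conditions: 3, Mg, THF; CuBr·SMe2 (5 mol%), 1-[2-(diphenylphosphino)ferrocenyl]ethyldicyclohexylphosphine (6 mol%, the Josiphos antipode that gives 5S), t-BuOMe, −78 °C; cold 1 M HCl; then crude 4, H2O2 (30% aq), KF, KHCO3, THF–MeOH, rt
Reagents that add atoms: (chloromethyl)dimethyl(propan-2-yloxy)silane (3), CC(C)O[Si](C)(C)CCl; hydrogen peroxide, OO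
Why: Copper-catalysed enantioselective conjugate addition of a Grignard reagent to one of the two homotopic enone units, in which the chiral diphosphine selects the face and so sets C5 (the sense is to be established, see the assumption). Tamao oxidation then replaces C–Si by C–OH with retention, and the bicarbonate-buffered peroxide should leave the hindered enone untouched.

Step 3
Reactants: 5 (5S)-5-(hydroxymethyl)-4,4-dimethylcyclohex-2-en-1-one
Product: 6 (5S)-5-{[tert-butyl(diphenyl)silyl]oxymethyl}-4,4-dimethylcyclohex-2-en-1-one
Conditions: t-BuPh2SiCl, imidazole, DMF, rt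
Reagents that add atoms: tert-butyl(chloro)diphenylsilane, CC(C)(C)[Si](Cl)(c1ccccc1)c1ccccc1
Why: Standard silylation of a primary alcohol. The tert-butyldiphenylsilyl group is chosen because it should withstand the aqueous acid of step 8 and the hot acetic acid of step 11.

Step 4
Reactants: 6 (5S)-5-{[tert-butyl(diphenyl)silyl]oxymethyl}-4,4-dimethylcyclohex-2-en-1-one; 7 ethyl formate
Product: 8 (5R,6Z)-5-{[tert-butyl(diphenyl)silyl]oxymethyl}-6-(hydroxymethylidene)-4,4-dimethylcyclohex-2-en-1-one (enol form of the 6-formyl ketone)
Conditions: NaH (2 equiv), HCO2Et (5 equiv), EtOH (cat.), THF, 0 °C to rt; then 1 M HCl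
Reagents that add atoms: ethyl formate (7), CCOC=O
Why: Crossed Claisen formylation at the only enolisable carbon of the enone (C10; C2 is vinylic, C4 quaternary), driven by formation of the sodium salt of the 1,3-dicarbonyl product. The new carbon is the future C20.

Step 5
Reactants: 8 (5R,6Z)-5-{[tert-butyl(diphenyl)silyl]oxymethyl}-6-(hydroxymethylidene)-4,4-dimethylcyclohex-2-en-1-one; 9 pent-1-yn-3-one
Product: 10 (1S,6R)-6-{[tert-butyl(diphenyl)silyl]oxymethyl}-5,5-dimethyl-2-oxo-1-[(1E)-3-oxopent-1-en-1-yl]cyclohex-3-ene-1-carbaldehyde
Conditions: 9 (1.2 equiv), Et3N (10 mol%), CH2Cl2, 0 °C to rt; then I2 (2 mol%), rt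
Reagents that add atoms: pent-1-yn-3-one (9), CCC(=O)C#C
Why: Amine-catalysed Michael addition of a 1,3-dicarbonyl to a terminal ynone forms C10–C9 and the quaternary centre; any O-adduct should revert by addition–elimination while the C-adduct cannot. The acceptor should approach the planar C10 from the face of C5–H, opposite to the C5 silyloxymethyl group, so that the side chain is trans to C6 and the formyl carbon (C20) cis to it. Iodine equilibrates the enone to the E isomer.

Step 6
Reactants: 10 (1S,6R)-6-{[tert-butyl(diphenyl)silyl]oxymethyl}-5,5-dimethyl-2-oxo-1-[(1E)-3-oxopent-1-en-1-yl]cyclohex-3-ene-1-carbaldehyde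
Product: 11 (5R,6S)-5-{[tert-butyl(diphenyl)silyl]oxymethyl}-6-(hydroxymethyl)-4,4-dimethyl-6-[(1E)-3-oxopent-1-en-1-yl]cyclohex-2-en-1-one
Conditions: NaBH4 (0.3 equiv), CH2Cl2–EtOH, −78 °C; aq. NH4Cl
Reagents that add atoms: none
Why: Chemoselective borohydride reduction: at −78 °C an aldehyde, even an α-quaternary one, is reduced much faster than a conjugated ketone, so both enones should survive. The cold, nearly neutral quench avoids retro-aldol loss of formaldehyde from the β-hydroxy ketone.

Step 7
Reactants: 11 (5R,6S)-5-{[tert-butyl(diphenyl)silyl]oxymethyl}-6-(hydroxymethyl)-4,4-dimethyl-6-[(1E)-3-oxopent-1-en-1-yl]cyclohex-2-en-1-one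
Product: 12 (5R,6S)-5-{[tert-butyl(diphenyl)silyl]oxymethyl}-4,4-dimethyl-6-[(1E)-3-oxopent-1-en-1-yl]-6-{[(triethylsilyl)oxy]methyl}cyclohex-2-en-1-one
Conditions: Et3SiCl, imidazole, CH2Cl2, 0 °C
Reagents that add atoms: chlorotriethylsilane, CC[Si](Cl)(CC)CC
Why: Silylation of the neopentyl alcohol. The triethylsilyl ether prevents formation of an aluminium alkoxide in step 8 (which would chelate and activate the ring A ketone) and is far more acid-labile than the silyl ether at O6.

Step 8
Reactants: 12 (5R,6S)-5-{[tert-butyl(diphenyl)silyl]oxymethyl}-4,4-dimethyl-6-[(1E)-3-oxopent-1-en-1-yl]-6-{[(triethylsilyl)oxy]methyl}cyclohex-2-en-1-one; 13 buta-1,3-diene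
Product: 15 (5R,6S)-5-{[tert-butyl(diphenyl)silyl]oxymethyl}-6-(hydroxymethyl)-4,4-dimethyl-6-[(1R,6R)-6-propanoylcyclohex-3-en-1-yl]cyclohex-2-en-1-one, via triethylsilyl ether 14 (not isolated)
Conditions: 13 (excess), Me2AlCl (2 equiv), CH2Cl2, −78 to 0 °C; then 1 M HCl, THF, rt
Reagents that add atoms: buta-1,3-diene (13), C=CC=C
Why: Lewis acid-promoted Diels–Alder reaction; the acyclic enone can adopt the reactive s-cis geometry and should react well before the s-trans-locked, β-neopentyl ring A enone, and suprafacial addition to the E-alkene gives C8/C9 trans (C8 is erased later). In the rotamer with C9–H over ring A and C9=C8 syn to C10–C20, the face turned toward C5 is screened by C5–H and the syn methyl on C4, so the diene should add from the C1 side and set C9 as required (9R in 15). The acidic work-up removes the triethylsilyl group only.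

Step 9
Reactants: 15 (5R,6S)-5-{[tert-butyl(diphenyl)silyl]oxymethyl}-6-(hydroxymethyl)-4,4-dimethyl-6-[(1R,6R)-6-propanoylcyclohex-3-en-1-yl]cyclohex-2-en-1-one; 16 1,1'-carbonyldiimidazole
Product: 17 [(1S,6R)-6-{[tert-butyl(diphenyl)silyl]oxymethyl}-5,5-dimethyl-2-oxo-1-[(1R,6R)-6-propanoylcyclohex-3-en-1-yl]cyclohex-3-en-1-yl]methyl 1H-imidazole-1-carboxylate
Conditions: 16 (1.5 equiv), CH2Cl2, rt
Reagents that add atoms: 1,1'-carbonyldiimidazole (16), O=C(n1ccnc1)n1ccnc1
Why: Acylation of the only hydroxyl group by carbonyldiimidazole gives the imidazole-1-carboxylate, which places the future C7 on O20. Ketones, alkene and silyl ether are inert under these neutral conditions.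

Step 10
Reactants: 17 [(1S,6R)-6-{[tert-butyl(diphenyl)silyl]oxymethyl}-5,5-dimethyl-2-oxo-1-[(1R,6R)-6-propanoylcyclohex-3-en-1-yl]cyclohex-3-en-1-yl]methyl 1H-imidazole-1-carboxylate
Product: 18 (5R,8S,9S,10S)-spiro lactone: ring A enone spiro-fused at C10 to the δ-lactone C10–C20H2–O–C7(=O)–C8–C9, which is cis-fused at C8–C9 to cyclohexene ring C (C12=C13); C8 carries the propanoyl group (C15–C17) cis to C9–H, and C5 the CH2OSi(t-Bu)Ph2 group
Conditions: NaH (1.3 equiv), THF, 0 °C to rt; AcOH (1.5 equiv), 0 °C
Reagents that add atoms: none
Why: NaH deprotonates the C15 ketone reversibly on both sides, and the imidazole set free shuttles protons, so the C8 and C16 enolates interconvert. Only the C8 enolate can reach the imidazole-1-carboxylate carbon through a six-membered transition state (C8–C9–C10–C20–O–C7); addition to C7 and loss of imidazolide form the C7–C8 bond and close the δ-lactone. The closest known reaction type is the intramolecular Claisen (Dieckmann-like) C-acylation of ketone enolates by carbonates or acyl imidazoles to cyclic β-keto esters. The ring closes in the 6-(enolexo)-exo-trig mode. The new stereocentre C8 is controlled by C9: allylic strain in the exocyclic enolate holds the C10 substituent axial on ring C, the tether delivers C7 to that face, and the lactone is therefore cis-fused with the propanoyl group axial and cis to C9–H (8S). The step needs C- over O-acylation and C8 over C16; O-acylation and attack from C16 would both require eight-membered rings, and the ring A ketone has no α-hydrogen and cannot form a competing enolate. Aldol or Michael additions of either enolate to ring A are reversible, whereas the acylation is not, because C8 becomes quaternary and imidazolide does not cleave the product. The C8 configuration of 17 is irrelevant since it is lost on enolisation.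

Step 11
Reactants: 18 (5R,8S,9S,10S)-spiro lactone with C8 propanoyl group and C12=C13 alkene
Product: 19 (5R,8S,9S,10S,13R)-16-deoxy tetracycle: ring D closed by the C13–C16 bond (bicyclo[3.2.1]octan-15-one with 16-methyl, epimers at C16), C6 O-tert-butyldiphenylsilyl ether
Conditions: Mn(OAc)3·2H2O (2.2 equiv), AcOH–EtOH (4:1), 80 °C, argon
Reagents that add atoms: none
Why: Oxidative free-radical cyclisation of an unsaturated ketone: trivalent manganese oxidises the only possible enol (C15=C16) to the C16 radical, which adds 5-exo-trig to C13 from the face that carries the axial propanoyl group, and the C12 radical is reduced by hydrogen abstraction from ethanol. C13 is fixed by the geometry of the bridge; the C16 configuration is not controlled and does not matter.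

Step 12
Reactants: 19 (5R,8S,9S,10S,13R)-16-deoxy tetracycle (epimers at C16)
Product: 20 (5R,8S,9S,10S,13R,16S)-6-O-tert-butyldiphenylsilyl ether of the target
Conditions: KN(SiMe3)2 (1.2 equiv), THF, −78 °C; 2-(phenylsulfonyl)-3-phenyloxaziridine (1.5 equiv); AcOH, −78 °C
Reagents that add atoms: 2-(phenylsulfonyl)-3-phenyloxaziridine, O=S(=O)(N1OC1c1ccccc1)c1ccccc1
Why: Enolate hydroxylation with an N-sulfonyloxaziridine; C16–H is the only acidic hydrogen, and both C16 epimers give the same potassium enolate. The oxidant should attack the two-carbon bridge from the exo face (the side of C14, away from C11/C12), placing OH exo and CH3 endo as in the target; the cold acidic quench limits ketol shift and retro-Claisen cleavage.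

Step 13
Reactants: 20 (5R,8S,9S,10S,13R,16S)-6-O-tert-butyldiphenylsilyl ether of the target
Product: 21 target CNP0530135.1, (5R,8S,9S,10S,13R,16S)
Conditions: HF·pyridine, pyridine, THF, 0 °C to rt
Reagents that add atoms: none
Why: Fluoride-mediated cleavage of the primary silyl ether under buffered acidic conditions. The β-keto lactone and the tertiary α-ketol, both base-sensitive, should be stable in this medium.

## Compound list

1 | 4,4-dimethylcyclohex-2-en-1-one | CC1(C)CCC(=O)C=C1 | starting material
2 | 4,4-dimethylcyclohexa-2,5-dien-1-one | CC1(C)C=CC(=O)C=C1 | intermediate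
3 | (chloromethyl)dimethyl(propan-2-yloxy)silane | CC(C)O[Si](C)(C)CCl | starting material
4 | (5S)-5-{[dimethyl(propan-2-yloxy)silyl]methyl}-4,4-dimethylcyclohex-2-en-1-one (not isolated) | CC1(C)C=CC(=O)C[C@@H]1C[Si](C)(C)OC(C)C | intermediate
5 | (5S)-5-(hydroxymethyl)-4,4-dimethylcyclohex-2-en-1-one | CC1(C)C=CC(=O)C[C@@H]1CO | intermediate
6 | (5S)-5-{[tert-butyl(diphenyl)silyl]oxymethyl}-4,4-dimethylcyclohex-2-en-1-one | CC1(C)C=CC(=O)C[C@@H]1CO[Si](c1ccccc1)(c1ccccc1)C(C)(C)C | intermediate
7 | ethyl formate | CCOC=O | starting material
8 | (5R,6Z)-5-{[tert-butyl(diphenyl)silyl]oxymethyl}-6-(hydroxymethylidene)-4,4-dimethylcyclohex-2-en-1-one | CC1(C)C=CC(=O)/C(=C\O)[C@@H]1CO[Si](c1ccccc1)(c1ccccc1)C(C)(C)C | intermediate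
9 | pent-1-yn-3-one | CCC(=O)C#C | starting material
10 | (1S,6R)-6-{[tert-butyl(diphenyl)silyl]oxymethyl}-5,5-dimethyl-2-oxo-1-[(1E)-3-oxopent-1-en-1-yl]cyclohex-3-ene-1-carbaldehyde | CC1(C)C=CC(=O)[C@@](C=O)(/C=C/C(=O)CC)[C@@H]1CO[Si](c1ccccc1)(c1ccccc1)C(C)(C)C | intermediate
11 | (5R,6S)-5-{[tert-butyl(diphenyl)silyl]oxymethyl}-6-(hydroxymethyl)-4,4-dimethyl-6-[(1E)-3-oxopent-1-en-1-yl]cyclohex-2-en-1-one | CC1(C)C=CC(=O)[C@@](CO)(/C=C/C(=O)CC)[C@@H]1CO[Si](c1ccccc1)(c1ccccc1)C(C)(C)C | intermediate
12 | (5R,6S)-5-{[tert-butyl(diphenyl)silyl]oxymethyl}-4,4-dimethyl-6-[(1E)-3-oxopent-1-en-1-yl]-6-{[(triethylsilyl)oxy]methyl}cyclohex-2-en-1-one | CC1(C)C=CC(=O)[C@@](CO[Si](CC)(CC)CC)(/C=C/C(=O)CC)[C@@H]1CO[Si](c1ccccc1)(c1ccccc1)C(C)(C)C | intermediate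
13 | buta-1,3-diene | C=CC=C | starting material
14 | (5R,6S)-5-{[tert-butyl(diphenyl)silyl]oxymethyl}-4,4-dimethyl-6-[(1R,6R)-6-propanoylcyclohex-3-en-1-yl]-6-{[(triethylsilyl)oxy]methyl}cyclohex-2-en-1-one (not isolated) | CC1(C)C=CC(=O)[C@@](CO[Si](CC)(CC)CC)([C@@H]2CC=CC[C@H]2C(=O)CC)[C@@H]1CO[Si](c1ccccc1)(c1ccccc1)C(C)(C)C | intermediate
15 | (5R,6S)-5-{[tert-butyl(diphenyl)silyl]oxymethyl}-6-(hydroxymethyl)-4,4-dimethyl-6-[(1R,6R)-6-propanoylcyclohex-3-en-1-yl]cyclohex-2-en-1-one | CC1(C)C=CC(=O)[C@@](CO)([C@@H]2CC=CC[C@H]2C(=O)CC)[C@@H]1CO[Si](c1ccccc1)(c1ccccc1)C(C)(C)C | intermediate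
16 | 1,1'-carbonyldiimidazole | O=C(n1ccnc1)n1ccnc1 | starting material
17 | [(1S,6R)-6-{[tert-butyl(diphenyl)silyl]oxymethyl}-5,5-dimethyl-2-oxo-1-[(1R,6R)-6-propanoylcyclohex-3-en-1-yl]cyclohex-3-en-1-yl]methyl 1H-imidazole-1-carboxylate (precursor of the key step) | CC1(C)C=CC(=O)[C@@](COC(=O)n2ccnc2)([C@@H]2CC=CC[C@H]2C(=O)CC)[C@@H]1CO[Si](c1ccccc1)(c1ccccc1)C(C)(C)C | intermediate
18 | (5R,8S,9S,10S)-spiro lactone: C20–O–C7(=O) δ-lactone spiro at C10 to the ring A enone and cis-fused at C8–C9 to cyclohex-12-ene ring C, C8 propanoyl cis to C9–H, C6 O-tert-butyldiphenylsilyl (product of the key step) | CC1(C)C=CC(=O)[C@]2(COC(=O)[C@@]3(C(=O)CC)CC=CC[C@H]32)[C@@H]1CO[Si](c1ccccc1)(c1ccccc1)C(C)(C)C | intermediate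
19 | (5R,8S,9S,10S,13R)-16-deoxy tetracycle, C6 O-tert-butyldiphenylsilyl, both configurations at C16 | CC1(C)C=CC(=O)[C@]2(COC(=O)[C@@]34C[C@@H](CC[C@H]32)C(C)C4=O)[C@@H]1CO[Si](c1ccccc1)(c1ccccc1)C(C)(C)C | intermediate
20 | (5R,8S,9S,10S,13R,16S)-6-O-tert-butyldiphenylsilyl ether of the target | CC1(C)C=CC(=O)[C@]2(COC(=O)[C@@]34C[C@@H](CC[C@H]32)[C@](C)(O)C4=O)[C@@H]1CO[Si](c1ccccc1)(c1ccccc1)C(C)(C)C | intermediate
21 | CNP0530135.1, (5R,8S,9S,10S,13R,16S): 16-hydroxy-16-methyl-15-oxo 7,20-spirolactone with ring A enone and C6 hydroxymethyl | CC1(C)C=CC(=O)[C@]2(COC(=O)[C@@]34C[C@@H](CC[C@H]32)[C@](C)(O)C4=O)[C@@H]1CO | target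

## Step count and least certain steps

Total step count: 13. Longest linear sequence: 13 steps, from 1 to 21 (all other inputs are purchased).

Step 10 (key step). What may go wrong: retro-Michael cleavage of the congested C9–C10 bond from the C8 enolate (the C15/C1 pair is a 1,5-dicarbonyl), or aldol capture of the C16 enolate by the C1 ketone before proton transfer has reached C8. Both are consequences of a free alkali enolate next to a strained quaternary–tertiary bond. Fallback: setting out from 15, the alcohol is converted with bis(pentafluorophenyl) carbonate and DMAP into the pentafluorophenyl carbonate F1, and the ring is closed by soft enolisation (MgBr2·OEt2, i-Pr2NEt, CH2Cl2), a known way to C-acylate ketones with activated esters. Enolisation is then reversible and magnesium-bound, no free alkali enolate is present, and the route is rejoined at 18.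

Step 8. What may go wrong: insufficient facial discrimination at C9 (the three substituents on C10 differ only moderately as seen from C9), sluggish cycloaddition at the β-neopentyl dienophile, and, if the temperature has to be raised, cycloaddition at the ring A enone. Fallback: the C9–C10 bond is made with ring C already in place. Buta-1,3-diene 13 and pent-1-yn-3-one 9 are heated in toluene to give 1-(cyclohexa-1,4-dien-1-yl)propan-1-one F2. Setting out from 8, Michael addition to F2 (catalytic DBU, or a cinchona-derived amine–thiourea if catalyst control of the C9 face is wanted) gives the aldehyde F3, and reduction with NaBH4 at −78 °C rejoins the route at 15. C9 is then set in a different bond-forming event with different steric determinants, and steps 5 to 8 are bypassed.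

Step 5. What may go wrong: erosion or reversal of the facial selectivity at C10, since one face of the planar carbon is flanked by the C5 substituent and the other by the syn methyl on C4; incomplete equilibration to the E-enone would also lower the efficiency of step 8. Fallback for a preference syn to C6: the order of the two C10 substituents is inverted. Setting out from 8, aldol reaction with aqueous formaldehyde (KHCO3, THF) gives the hydroxymethyl aldehyde F4, in which the later-introduced hydroxymethyl group is C20 and the formyl group is C9. Silylation (Et3SiCl, imidazole) gives F5, and Horner–Wadsworth–Emmons olefination with diethyl (2-oxobutyl)phosphonate (LiCl, i-Pr2NEt, MeCN) rejoins the route at 12. If both faces react to a similar extent, neither order helps and the epimers would have to be separated at 11.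

Step 2. What may go wrong: low enantioface selectivity with the bulky silylmethyl Grignard reagent on the dienone, competing 1,2-addition, and epoxidation of the enone by peroxide during the C–Si oxidation. Fallback: setting out from 2, rhodium-catalysed asymmetric 1,4-addition of potassium vinyltrifluoroborate ([Rh(acac)(C2H4)2], BINAP antipode chosen for the required series, toluene–water, heat) gives the vinyl enone F6. Ozonolysis of the electron-rich vinyl group (O3, CH2Cl2, pyridine, −78 °C; Me2S) gives the aldehyde F7, which is reduced at once with NaBH(OAc)3 to avoid epimerisation at C5, rejoining the route at 5.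

Step 11. What may go wrong: slow enolisation of the hindered ketone with decomposition in hot acetic acid, 6-exo closure at C12 to the bicyclo[2.2.2]octane, or further oxidation at C16 once ring D is closed. Fallback: setting out from 18, the lithium enolate (LiN(SiMe3)2, THF, −78 °C; only C16 can be deprotonated) is brominated with N-bromosuccinimide to the α-bromo ketone F8, and reductive radical cyclisation (Bu3SnH, AIBN, benzene, 80 °C) rejoins the route at 19 with the same 5-exo closure but without an oxidant.

## Further compounds

F1 | step 10 | [(1S,6R)-6-{[tert-butyl(diphenyl)silyl]oxymethyl}-5,5-dimethyl-2-oxo-1-[(1R,6R)-6-propanoylcyclohex-3-en-1-yl]cyclohex-3-en-1-yl]methyl pentafluorophenyl carbonate | CC1(C)C=CC(=O)[C@@](COC(=O)Oc2c(F)c(F)c(F)c(F)c2F)([C@@H]2CC=CC[C@H]2C(=O)CC)[C@@H]1CO[Si](c1ccccc1)(c1ccccc1)C(C)(C)C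
F2 | step 8 | 1-(cyclohexa-1,4-dien-1-yl)propan-1-one | CCC(=O)C1=CCC=CC1
F3 | step 8 | (1S,6R)-6-{[tert-butyl(diphenyl)silyl]oxymethyl}-5,5-dimethyl-2-oxo-1-[(1R,6R)-6-propanoylcyclohex-3-en-1-yl]cyclohex-3-ene-1-carbaldehyde | CC1(C)C=CC(=O)[C@@](C=O)([C@@H]2CC=CC[C@H]2C(=O)CC)[C@@H]1CO[Si](c1ccccc1)(c1ccccc1)C(C)(C)C
F4 | step 5 | (1S,6R)-6-{[tert-butyl(diphenyl)silyl]oxymethyl}-1-(hydroxymethyl)-5,5-dimethyl-2-oxocyclohex-3-ene-1-carbaldehyde | CC1(C)C=CC(=O)[C@@](CO)(C=O)[C@@H]1CO[Si](c1ccccc1)(c1ccccc1)C(C)(C)C
F5 | step 5 | (1S,6R)-6-{[tert-butyl(diphenyl)silyl]oxymethyl}-5,5-dimethyl-2-oxo-1-{[(triethylsilyl)oxy]methyl}cyclohex-3-ene-1-carbaldehyde | CC1(C)C=CC(=O)[C@@](CO[Si](CC)(CC)CC)(C=O)[C@@H]1CO[Si](c1ccccc1)(c1ccccc1)C(C)(C)C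
F6 | step 2 | (5R)-5-ethenyl-4,4-dimethylcyclohex-2-en-1-one | CC1(C)C=CC(=O)C[C@@H]1C=C
F7 | step 2 | (1S)-2,2-dimethyl-5-oxocyclohex-3-ene-1-carbaldehyde | CC1(C)C=CC(=O)C[C@@H]1C=O
F8 | step 11 | 16-bromo derivative of 18 (C8 2-bromopropanoyl, both configurations at C16) | CC1(C)C=CC(=O)[C@]2(COC(=O)[C@@]3(C(=O)C(C)Br)CC=CC[C@H]32)[C@@H]1CO[Si](c1ccccc1)(c1ccccc1)C(C)(C)C
A1 | alternative 1 | spiro lactone with C8 propanoyl group and C12=C13 alkene, C6 tert-butyldimethylsilyl ether | CC1(C)C=CC(=O)[C@]2(COC(=O)[C@@]3(C(=O)CC)CC=CC[C@H]32)[C@@H]1CO[Si](C)(C)C(C)(C)C
A2 | alternative 1 | 16-deoxy target as C6 tert-butyldimethylsilyl ether | CC1(C)C=CC(=O)[C@]2(COC(=O)[C@@]34C[C@@H](CC[C@H]32)[C@@H](C)C4=O)[C@@H]1CO[Si](C)(C)C(C)(C)C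
A3 | alternative 2 | 1-[2-(benzyloxymethyl)oxiran-2-yl]-2-{[tert-butyl(dimethyl)silyl]oxymethyl}-3,3-dimethylcyclopentan-1-ol | CC1(C)CC[C@@](O)([C@@]2(COCc3ccccc3)CO2)[C@@H]1CO[Si](C)(C)C(C)(C)C
A4 | alternative 2 | 2-(benzyloxymethyl)-2-(hydroxymethyl)cyclohexanone ring A block | CC1(C)CCC(=O)[C@](COCc2ccccc2)(CO)[C@@H]1CO[Si](C)(C)C(C)(C)C
A5 | alternative 3 | ring A enone with the C20 3-oxopentanoate ester and the C9 (1E)-3-oxopenta-1,4-dien-1-yl group | CC1(C)C=CC(=O)[C@@](COC(=O)CC(=O)CC)(/C=C/C(=O)C=C)[C@@H]1CO[Si](C)(C)C(C)(C)C
A6 | alternative 3 | spiro lactone with ring C as the C12 ketone and C8 propanoyl group | CC1(C)C=CC(=O)[C@]2(COC(=O)[C@@]3(C(=O)CC)CCC(=O)C[C@H]32)[C@@H]1CO[Si](C)(C)C(C)(C)C
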